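**Retrosynthetic overview**
1. Target 21 comes from the fully protected trimer 19 (five aryl N,N-diethylcarbamates, two MOM ethers) by a one-pot hydride/acid deprotection.
2. Each trans-2,3-diaryl-2,3-dihydrobenzofuran is cut at C2–C3 and O1–C2: an o-quinone methide (O1, C7a, C3a, C3) plus 4-(methoxymethoxy)phenyldiazomethane 9 (C2), joined in a chiral-squaramide-catalysed [4+1] annulation; 9 is made once from aldehyde 7 as a cold stock solution.
3. Each o-quinone methide precursor comes from ortho-lithiation of a resorcinol bis(carbamate) between its two carbamates, addition to an aryl aldehyde, and an O-to-O carbamoyl shift that frees one phenol and creates the benzylic leaving group.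
4. Ring order: the dihydrobenzofuran of unit B (2S,3S; carries the 3,5-dihydroxyphenyl) is formed first (step 5); after union with lithiated resveratrol tris(carbamate) (step 7), the dihydrobenzofuran of unit A (2R,3R; carries the styryl arm) is formed with the enantiomeric catalyst (step 8).
5. Building blocks: 3,5-dihydroxybenzaldehyde 1 (used twice), 4-(methoxymethoxy)benzaldehyde 7, resveratrol 13.

Assumption: the first run shows which enantiomer of catalyst Sq gives the (2S,3S) ring; that one is used in step 5 and the other in step 8 (7 and 2-(trifluoromethyl)benzenesulfonohydrazide are taken as purchasable).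

Catalysts: the two enantiomers of Sq = 3-{[3,5-bis(trifluoromethyl)phenyl]amino}-4-{[trans-2-(piperidin-1-yl)cyclohexyl]amino}cyclobut-3-ene-1,2-dione, O=C1C(Nc2cc(C(F)(F)F)cc(C(F)(F)F)c2)=C(NC2CCCCC2N2CCCCC2)C1=O; the SMILES omits the configuration of Sq.

**Route**

Step 1
Reactants: 1 3,5-dihydroxybenzaldehyde
Product: 2 5-formyl-1,3-phenylene bis(N,N-diethylcarbamate)
Conditions: Et2NCOCl (2.5 equiv), K2CO3, MeCN, 80 °C
Reagents that add atoms: N,N-diethylcarbamoyl chloride, CCN(CC)C(Cl)=O
Why: O-carbamoylation of both phenols (acyl substitution) installs the ortho-directing groups; 2 serves later both as precursor of 3 and as electrophile.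

Step 2
Reactants: 2 5-formyl-1,3-phenylene bis(N,N-diethylcarbamate)
Product: 3 5-(dimethoxymethyl)-1,3-phenylene bis(N,N-diethylcarbamate)
Conditions: HC(OMe)3, MeOH, p-TsOH (2 mol%), rt; Et3N quench
Reagents that add atoms: trimethyl orthoformate, COC(OC)OC; methanol, CO
Why: Acid-catalysed acetalisation masks the aldehyde against the organolithium of step 3 and the diazoalkane of step 5.

Step 3
Reactants: 3 5-(dimethoxymethyl)-1,3-phenylene bis(N,N-diethylcarbamate); 2 5-formyl-1,3-phenylene bis(N,N-diethylcarbamate)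
Product: 6 racemic phenol–benzylic carbamate (o-quinone methide precursor of unit B), via aryllithium 4 (not isolated), via lithium alkoxide 5 (not isolated)
Conditions: s-BuLi (1.1 equiv), TMEDA, THF, −78 °C, 1 h; add 2, −78 → −40 °C; AcOH, −78 °C
Reagents that add atoms: none
Why: Snieckus directed ortho-metalation between two cooperating O-carbamates, 1,2-addition to aldehyde 2, then anionic O-to-O carbamoyl transfer through a six-membered tetrahedral intermediate (phenoxide is the better leaving group), which frees one phenol and puts a carbamate leaving group on the benzylic carbon; the carbinol stereocentre is racemic and is erased in step 5.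

Step 4
Reactants: 7 4-(methoxymethoxy)benzaldehyde
Product: 9 1-(diazomethyl)-4-(methoxymethoxy)benzene (cold titrated stock solution), via sulfonylhydrazone 8 (not isolated)
Conditions: 2-(CF3)C6H4SO2NHNH2 (1.0 equiv), CH2Cl2, 4 Å MS, rt, 2 h; cannula-filter onto NaH (1.1 equiv), PhMe, −40 → 0 °C, 1 h; cold filtration under Ar; ca. 0.2 M solution kept at −78 °C
Reagents that add atoms: 2-(trifluoromethyl)benzenesulfonohydrazide, NNS(=O)(=O)c1ccccc1C(F)(F)F
Why: Hydrazone condensation followed by Bamford–Stevens fragmentation of the sodium salt, which proceeds below room temperature because the electron-poor 2-(trifluoromethyl)benzenesulfinate is a good leaving group; filtration removes the sulfinate (a competing nucleophile for the o-quinone methides), and the solution is made on the scale needed for steps 5 and 8 or freshly before each.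

Step 5
Reactants: 6 racemic phenol–benzylic carbamate; 9 1-(diazomethyl)-4-(methoxymethoxy)benzene
Product: 12 (2S,3S)-6-formyl dihydrobenzofuran of unit B, via o-quinone methide 10 (not isolated), via dimethyl acetal 11 (not isolated)
Conditions: 9 (1.5 equiv, added over 4 h), K2CO3 (powdered, 2 equiv), catalyst Sq (10 mol%) in the enantiomer that leads to the (2S,3S) ring, 4 Å MS, PhMe/CH2Cl2 3:1, 0 °C; then 1 M HCl, THF, rt
Reagents that add atoms: water, O
Why: Proposed new method: K2CO3 converts 6 into o-quinone methide 10 (E1cB loss of diethylcarbamate from the phenoxide) while 9 is fed in slowly; 9 is only a moderate carbon nucleophile, so the unbound background addition is slow and the reaction runs through 10 hydrogen-bonded to the two squaramide N–H groups (ring carbonyl plus the neighbouring carbamate C=O as a two-point handle), the catalyst shielding one face of the exocyclic carbon and thereby setting C3; the diazonium phenolate then closes 5-exo with loss of N2 and sets C2 with the aryl group trans to the C3 aryl; the closest known reaction types are the base-mediated [4+1] annulation of o-quinone methides with sulfur ylides, its urea-catalysed asymmetric form with stabilised ylides, and the acid-promoted [4+1] of o-quinone methides with diazo esters; the acidic work-up hydrolyses the dimethyl acetal.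

Step 6
Reactants: 13 resveratrol
Product: 14 resveratrol tris(N,N-diethylcarbamate)
Conditions: Et2NCOCl (3.6 equiv), K2CO3, MeCN, 80 °C
Reagents that add atoms: N,N-diethylcarbamoyl chloride, CCN(CC)C(Cl)=O
Why: Same O-carbamoylation as in step 1; the two resorcinol carbamates become the directing groups and all three phenols are protected alike.

Step 7
Reactants: 14 resveratrol tris(N,N-diethylcarbamate); 12 (2S,3S)-6-formyl dihydrobenzofuran of unit B
Product: 17 phenol–benzylic carbamate (o-quinone methide precursor of unit A; 1:1 epimers at the carbinol carbon), via aryllithium 15 (not isolated), via lithium alkoxide 16 (not isolated)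
Conditions: lithium 2,2,6,6-tetramethylpiperidide (from n-BuLi + 2,2,6,6-tetramethylpiperidine, 1.5 equiv), 14 (1.5 equiv), THF, −78 °C, 1 h; add 12 (1.0 equiv), −78 → −40 °C; AcOH, −78 °C
Reagents that add atoms: none
Why: Directed ortho-metalation at the doubly activated position with a non-nucleophilic amide base (no carbolithiation of the stilbene), fast 1,2-addition to the aldehyde at −78 °C, and the same anionic O-to-O carbamoyl transfer as in step 3; the carbinol centre is erased in step 8 and the (2S,3S) centres are untouched.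

Step 8
Reactants: 17 phenol–benzylic carbamate; 9 1-(diazomethyl)-4-(methoxymethoxy)benzene
Product: 19 fully protected trimer with (2R,3R) unit A and (2S,3S) unit B, via o-quinone methide 18 (not isolated)
Conditions: 9 (1.5 equiv, added over 4 h), K2CO3 (powdered, 2 equiv), catalyst Sq (10 mol%) in the enantiomer that leads to (2R,3R) unit A, 4 Å MS, PhMe/CH2Cl2 3:1, 0 °C
Reagents that add atoms: none
Why: Proposed new method: the same squaramide-catalysed o-quinone methide/aryldiazomethane [4+1] annulation as in step 5 (K2CO3 releases 18 from 17; closest known types as given there), now with the enantiomeric catalyst; the existing stereocentres lie para across the benzene ring of unit B and exert little bias, so the catalyst sets the new C3 as R and the N2-releasing ring closure sets C2 trans (2R,3R); material from the minor enantiomer of 12 ends up as diastereomers that are removed on silica.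

Step 9
Reactants: 19 fully protected trimer
Product: 21 target CNP0248228.3, via bis(methoxymethyl) ether 20 (not isolated)
Conditions: LiAlH4 (excess), THF, 0 → 50 °C; then MeOH, HCl (to 2 M), 40 °C
Reagents that add atoms: none
Why: Hydride cleavage of the five aryl carbamates is done while both 2-aryl groups still carry MOM ethers, so no para-phenoxide can open a dihydrobenzofuran to a reducible quinone methide; the acid stage then removes the MOM ethers by transacetalisation, and any reversible C2–O ionisation can only return the favoured trans rings with C3 untouched.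

**Compound list**
1 | 3,5-dihydroxybenzaldehyde | O=Cc1cc(O)cc(O)c1 | starting material
2 | 5-formyl-1,3-phenylene bis(N,N-diethylcarbamate) | O=Cc1cc(OC(=O)N(CC)CC)cc(OC(=O)N(CC)CC)c1 | intermediate
3 | 5-(dimethoxymethyl)-1,3-phenylene bis(N,N-diethylcarbamate) | COC(OC)c1cc(OC(=O)N(CC)CC)cc(OC(=O)N(CC)CC)c1 | intermediate
4 | 2-lithio derivative of 3 (lithium between the two carbamate-bearing carbons) | COC(OC)c1cc(OC(=O)N(CC)CC)c([Li])c(OC(=O)N(CC)CC)c1 | intermediate
5 | lithium [2,6-bis(diethylcarbamoyloxy)-4-(dimethoxymethyl)phenyl][3,5-bis(diethylcarbamoyloxy)phenyl]methoxide (racemic) | [Li]OC(c1cc(OC(=O)N(CC)CC)cc(OC(=O)N(CC)CC)c1)c1c(OC(=O)N(CC)CC)cc(C(OC)OC)cc1OC(=O)N(CC)CC | intermediate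
6 | [3,5-bis(diethylcarbamoyloxy)phenyl][2-(diethylcarbamoyloxy)-4-(dimethoxymethyl)-6-hydroxyphenyl]methyl N,N-diethylcarbamate (racemic) | CCN(CC)C(=O)OC(c1cc(OC(=O)N(CC)CC)cc(OC(=O)N(CC)CC)c1)c1c(O)cc(C(OC)OC)cc1OC(=O)N(CC)CC | intermediate
7 | 4-(methoxymethoxy)benzaldehyde | COCOc1ccc(C=O)cc1 | starting material
8 | (E)-N'-[4-(methoxymethoxy)benzylidene]-2-(trifluoromethyl)benzenesulfonohydrazide | COCOc1ccc(/C=N/NS(=O)(=O)c2ccccc2C(F)(F)F)cc1 | intermediate
9 | 1-(diazomethyl)-4-(methoxymethoxy)benzene (used as a cold titrated solution) | COCOc1ccc(C=[N+]=[N-])cc1 | intermediate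
10 | o-quinone methide: 6-[3,5-bis(diethylcarbamoyloxy)benzylidene]-5-(diethylcarbamoyloxy)-3-(dimethoxymethyl)cyclohexa-2,4-dien-1-one | O=C1C=C(C(OC)OC)C=C(OC(=O)N(CC)CC)C1=Cc1cc(OC(=O)N(CC)CC)cc(OC(=O)N(CC)CC)c1 | intermediate
11 | (2S,3S)-3-[3,5-bis(diethylcarbamoyloxy)phenyl]-6-(dimethoxymethyl)-2-[4-(methoxymethoxy)phenyl]-2,3-dihydro-1-benzofuran-4-yl N,N-diethylcarbamate (trans) | COC(OC)c1cc(OC(=O)N(CC)CC)c2c(c1)O[C@H](c1ccc(OCOC)cc1)[C@H]2c1cc(OC(=O)N(CC)CC)cc(OC(=O)N(CC)CC)c1 | intermediate
12 | (2S,3S)-3-[3,5-bis(diethylcarbamoyloxy)phenyl]-6-formyl-2-[4-(methoxymethoxy)phenyl]-2,3-dihydro-1-benzofuran-4-yl N,N-diethylcarbamate (trans) | O=Cc1cc(OC(=O)N(CC)CC)c2c(c1)O[C@H](c1ccc(OCOC)cc1)[C@H]2c1cc(OC(=O)N(CC)CC)cc(OC(=O)N(CC)CC)c1 | intermediate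
13 | resveratrol, (E)-3,4',5-trihydroxystilbene | Oc1ccc(/C=C/c2cc(O)cc(O)c2)cc1 | starting material
14 | resveratrol tris(N,N-diethylcarbamate) | CCN(CC)C(=O)Oc1ccc(/C=C/c2cc(OC(=O)N(CC)CC)cc(OC(=O)N(CC)CC)c2)cc1 | intermediate
15 | aryllithium from 14 (lithium between the two carbamates of the resorcinol ring) | CCN(CC)C(=O)Oc1ccc(/C=C/c2cc(OC(=O)N(CC)CC)c([Li])c(OC(=O)N(CC)CC)c2)cc1 | intermediate
16 | lithium alkoxide from 15 and 12 (epimers at the carbinol carbon) | [Li]OC(c1cc(OC(=O)N(CC)CC)c2c(c1)O[C@H](c1ccc(OCOC)cc1)[C@H]2c1cc(OC(=O)N(CC)CC)cc(OC(=O)N(CC)CC)c1)c1c(OC(=O)N(CC)CC)cc(/C=C/c2ccc(OC(=O)N(CC)CC)cc2)cc1OC(=O)N(CC)CC | intermediate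
17 | [6-yl of the (2S,3S)-dihydrobenzofuran of 12][2-(diethylcarbamoyloxy)-4-{(E)-2-[4-(diethylcarbamoyloxy)phenyl]ethenyl}-6-hydroxyphenyl]methyl N,N-diethylcarbamate (epimers at the carbinol carbon) | CCN(CC)C(=O)OC(c1cc(OC(=O)N(CC)CC)c2c(c1)O[C@H](c1ccc(OCOC)cc1)[C@H]2c1cc(OC(=O)N(CC)CC)cc(OC(=O)N(CC)CC)c1)c1c(O)cc(/C=C/c2ccc(OC(=O)N(CC)CC)cc2)cc1OC(=O)N(CC)CC | intermediate
18 | o-quinone methide from 17: 6-(arylmethylidene)-5-(diethylcarbamoyloxy)-3-[(E)-4-(diethylcarbamoyloxy)styryl]cyclohexa-2,4-dien-1-one, aryl = C6 of the unit B dihydrobenzofuran | O=C1C=C(/C=C/c2ccc(OC(=O)N(CC)CC)cc2)C=C(OC(=O)N(CC)CC)C1=Cc1cc(OC(=O)N(CC)CC)c2c(c1)O[C@H](c1ccc(OCOC)cc1)[C@H]2c1cc(OC(=O)N(CC)CC)cc(OC(=O)N(CC)CC)c1 | intermediate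
19 | protected trimer: target skeleton with OCONEt2 on the stilbene phenol, on both dihydrobenzofuran C4 oxygens and on the 3,5-positions of the pendant aryl, and OMOM on both 2-aryl para oxygens; (2R,3R) unit A, (2S,3S) unit B | CCN(CC)C(=O)Oc1ccc(/C=C/c2cc(OC(=O)N(CC)CC)c3c(c2)O[C@@H](c2ccc(OCOC)cc2)[C@@H]3c2cc(OC(=O)N(CC)CC)c3c(c2)O[C@H](c2ccc(OCOC)cc2)[C@H]3c2cc(OC(=O)N(CC)CC)cc(OC(=O)N(CC)CC)c2)cc1 | intermediate
20 | pentaphenol bis(methoxymethyl) ether (target with OMOM on both 2-aryl para oxygens) | Oc1ccc(/C=C/c2cc(O)c3c(c2)O[C@@H](c2ccc(OCOC)cc2)[C@@H]3c2cc(O)c3c(c2)O[C@H](c2ccc(OCOC)cc2)[C@H]3c2cc(O)cc(O)c2)cc1 | intermediate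
21 | (2R,3R)-3-[(2S,3S)-3-(3,5-dihydroxyphenyl)-4-hydroxy-2-(4-hydroxyphenyl)-2,3-dihydro-1-benzofuran-6-yl]-2-(4-hydroxyphenyl)-6-[(E)-2-(4-hydroxyphenyl)ethenyl]-2,3-dihydro-1-benzofuran-4-ol | Oc1ccc(/C=C/c2cc(O)c3c(c2)O[C@@H](c2ccc(O)cc2)[C@@H]3c2cc(O)c3c(c2)O[C@H](c2ccc(O)cc2)[C@H]3c2cc(O)cc(O)c2)cc1 | target

**Step count**
Total: 9 steps. Longest linear sequence: 7 steps (1, 2, 3, 5, 7, 8, 9).

**Steps most likely to fail**

Step 5 (the proposed new annulation, repeated in step 8). Risks are low enantioselectivity, protonation, dimerisation or decay of the diazoalkane, loss of N2 with 1,2-hydride shift to a stilbene instead of ring closure, and oligomerisation of the o-quinone methide. The fallback uses known chemistry, sets out from 6 and 7 and comes back at 12. Aldehyde 7 is reduced (NaBH4, MeOH) to [4-(methoxymethoxy)phenyl]methanol F1, converted (CBr4, PPh3, CH2Cl2, 0 °C) into 1-(bromomethyl)-4-(methoxymethoxy)benzene F2, and alkylated onto tetrahydrothiophene (acetone, rt) to give 1-[4-(methoxymethoxy)benzyl]tetrahydrothiophenium bromide F3. With Cs2CO3 in CH2Cl2 at rt this salt gives the sulfonium ylide F4, which undergoes the established base-mediated [4+1] annulation with o-quinone methide 10 released from 6. This gives the racemic trans acetal F5 and, after 1 M HCl/THF, the racemic trans aldehyde F6; preparative chiral SFC then delivers the (2S,3S) enantiomer 12.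

Step 7 (fragment union). The basic aryllithium 15 may deprotonate the doubly benzylic C3–H of 12 (para to the formyl group) and open the ring, or the phenoxide may eliminate early to the o-quinone methide. The fallback sets out from 14 and comes back at 17. Aryllithium 15 is quenched with I2 to give the isolable 2-iodo-5-[(E)-4-(diethylcarbamoyloxy)styryl]-1,3-phenylene bis(N,N-diethylcarbamate) F7. Iodine–magnesium exchange (i-PrMgCl·LiCl, THF, −40 °C) gives the much less basic arylmagnesium chloride F8, which adds to 12 to give the magnesium alkoxide F9. Warming to 0 °C brings about the same O-to-O carbamoyl shift, and AcOH quench gives 17.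

Step 9 (one-pot global deprotection). Five hindered carbamates need forcing LiAlH4 treatment, and the stilbene/resorcinol system is acid-sensitive. The fallback sets out from 19 and comes back at 21 in two chemoselective stages. Cp2Zr(H)Cl (zirconocene chloride hydride, THF, rt) cleaves the aryl carbamates reductively and 20 is now isolated. ZnBr2 with n-PrSH (CH2Cl2, 0 °C, 10 min) then removes the two MOM ethers without protic acid. No compound outside the list is formed (none F0).

**Further compounds**
F1 | step 5 | [4-(methoxymethoxy)phenyl]methanol | COCOc1ccc(CO)cc1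
F2 | step 5 | 1-(bromomethyl)-4-(methoxymethoxy)benzene | COCOc1ccc(CBr)cc1
F3 | step 5 | 1-[4-(methoxymethoxy)benzyl]tetrahydrothiophenium bromide | COCOc1ccc(C[S+]2CCCC2)cc1.[Br-]
F4 | step 5 | sulfonium ylide of F3 | COCOc1ccc([CH-][S+]2CCCC2)cc1
F5 | step 5 | racemic trans acetal (11 plus its enantiomer) | COC(OC)c1cc(OC(=O)N(CC)CC)c2c(c1)O[C@H](c1ccc(OCOC)cc1)[C@H]2c1cc(OC(=O)N(CC)CC)cc(OC(=O)N(CC)CC)c1.COC(OC)c1cc(OC(=O)N(CC)CC)c2c(c1)O[C@@H](c1ccc(OCOC)cc1)[C@@H]2c1cc(OC(=O)N(CC)CC)cc(OC(=O)N(CC)CC)c1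
F6 | step 5 | racemic trans aldehyde (12 plus its enantiomer) | O=Cc1cc(OC(=O)N(CC)CC)c2c(c1)O[C@H](c1ccc(OCOC)cc1)[C@H]2c1cc(OC(=O)N(CC)CC)cc(OC(=O)N(CC)CC)c1.O=Cc1cc(OC(=O)N(CC)CC)c2c(c1)O[C@@H](c1ccc(OCOC)cc1)[C@@H]2c1cc(OC(=O)N(CC)CC)cc(OC(=O)N(CC)CC)c1
F7 | step 7 | 2-iodo-5-[(E)-4-(diethylcarbamoyloxy)styryl]-1,3-phenylene bis(N,N-diethylcarbamate) | CCN(CC)C(=O)Oc1ccc(/C=C/c2cc(OC(=O)N(CC)CC)c(I)c(OC(=O)N(CC)CC)c2)cc1
F8 | step 7 | arylmagnesium chloride from F7 | CCN(CC)C(=O)Oc1ccc(/C=C/c2cc(OC(=O)N(CC)CC)c([Mg]Cl)c(OC(=O)N(CC)CC)c2)cc1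
F9 | step 7 | chloromagnesium alkoxide from F8 and 12 | Cl[Mg]OC(c1cc(OC(=O)N(CC)CC)c2c(c1)O[C@H](c1ccc(OCOC)cc1)[C@H]2c1cc(OC(=O)N(CC)CC)cc(OC(=O)N(CC)CC)c1)c1c(OC(=O)N(CC)CC)cc(/C=C/c2ccc(OC(=O)N(CC)CC)cc2)cc1OC(=O)N(CC)CC
F0 | step 9 | none | none
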